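**Plan**

1. Retrosynthesis: remove the two silyl groups, then cut the C2–C3 bond of the pyranone and re-attach C2 to the oxygen of the C3 hydroxyl. This gives a seven-membered 2-aryl-1,3-benzodioxepin-5-one, which is cut at both acetal C–O bonds into a 2-hydroxy-1-(2-hydroxyaryl)ethanone and 4-silyloxybenzaldehyde.
2. Enabling feature: C2 is both the benzylic ether carbon on O1 (carrying a p-oxygenated aryl group) and the neighbour of the α-ketol C3(OH)–C4(=O). An acetal carbon placed between O1 and the C3 oxygen can ionize on the C3–O side to an O1-stabilized oxocarbenium ion that stays tied to the enediolate of the ketol.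
3. Forward: the A ring is built from 2',4'-dihydroxyacetophenone (diiodination, 4-O-silylation, double Stille prenylation, enolate hydroxylation). Acetalization closes the seven-membered ring, an O-to-C 1,2-shift of C2 contracts it to the chroman-4-one, and fluoride removes both silyl groups.
4. Stereochemistry: the acetal is racemic and its stereocentre is erased. C3 and C2 are both created in the ring contraction, C3 by the face of a chiral nickel–bis(oxazoline)-bound enediolate and C2 by trans (diequatorial) closure onto the E-oxocarbenium ion.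

Key step: step 7

Remark: atom numbers are those of the chroman-4-one (O1, C2, C3, C4, C4a–C8a). The sense of induction in step 7 is to be established on the first run.

**Route**

Step 1
Reactants: 1 1-(2,4-dihydroxyphenyl)ethan-1-one
Product: 2 1-(2,4-dihydroxy-3,5-diiodophenyl)ethan-1-one
Conditions: NIS (2.1 equiv), TsOH·H2O (cat.), MeCN, 0 °C to rt
Reagents that add atoms: N-iodosuccinimide, O=C1CCC(=O)N1I
Why: Electrophilic aromatic iodination; C3 and C5 are each ortho/para to both hydroxyl groups, whereas C6 is meta to both.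

Step 2
Reactants: 2 1-(2,4-dihydroxy-3,5-diiodophenyl)ethan-1-one
Product: 3 1-{4-[(tert-butyldimethylsilyl)oxy]-2-hydroxy-3,5-diiodophenyl}ethan-1-one
Conditions: TBSCl (1.05 equiv), imidazole (2.2 equiv), DMF, 0 °C to rt
Reagents that add atoms: tert-butyldimethylsilyl chloride, CC(C)(C)[Si](C)(C)Cl
Why: Selective O-silylation; the 4-OH is the more acidic phenol and is not tied up in the hydrogen bond to the acetyl group that deactivates the 2-OH.

Step 3
Reactants: 3 1-{4-[(tert-butyldimethylsilyl)oxy]-2-hydroxy-3,5-diiodophenyl}ethan-1-one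
Product: 4 1-{4-[(tert-butyldimethylsilyl)oxy]-2-hydroxy-3,5-bis(3-methylbut-2-en-1-yl)phenyl}ethan-1-one
Conditions: tributyl(prenyl)stannane (2.6 equiv), Pd(PPh3)4 (10 mol%), DMF, 90 °C
Reagents that add atoms: tributyl(3-methylbut-2-en-1-yl)stannane, CCCC[Sn](CCCC)(CCCC)CC=C(C)C
Why: Double Stille cross-coupling of the aryl iodides; reductive elimination from the η3-prenylpalladium at its unsubstituted terminus should give the linear prenyl groups.

Step 4
Reactants: 4 1-{4-[(tert-butyldimethylsilyl)oxy]-2-hydroxy-3,5-bis(3-methylbut-2-en-1-yl)phenyl}ethan-1-one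
Product: 6 1-{4-[(tert-butyldimethylsilyl)oxy]-2-hydroxy-3,5-bis(3-methylbut-2-en-1-yl)phenyl}-2-hydroxyethan-1-one, via disodium phenoxide enolate 5 (not isolated)
Conditions: NaHMDS (2.3 equiv), THF, −78 °C; then 2-(phenylsulfonyl)-3-phenyloxaziridine (1.3 equiv), −78 °C; AcOH quench
Reagents that add atoms: sodium bis(trimethylsilyl)amide, C[Si](C)(C)[N-][Si](C)(C)C.[Na+] (sodium, in 5 only); 2-(phenylsulfonyl)-3-phenyloxaziridine, O=S(=O)(N1OC1c1ccccc1)c1ccccc1 (oxygen in 6)
Why: Enolate hydroxylation with an N-sulfonyloxaziridine; the methyl ketone has a single enolizable site, the phenoxide is inert to the oxidant, and the oxaziridine does not epoxidize the prenyl groups at low temperature.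

Step 5
Reactants: 7 4-[(tert-butyldimethylsilyl)oxy]benzaldehyde
Product: 8 tert-butyl[4-(dimethoxymethyl)phenoxy]dimethylsilane
Conditions: HC(OMe)3 (3 equiv), PPTS (cat.), MeOH, rt
Reagents that add atoms: trimethyl orthoformate, COC(OC)OC
Why: Acid-catalysed acetalization with the orthoformate as water scavenger; the aryl silyl ether tolerates the weak acid.

Step 6
Reactants: 6 1-{4-[(tert-butyldimethylsilyl)oxy]-2-hydroxy-3,5-bis(3-methylbut-2-en-1-yl)phenyl}-2-hydroxyethan-1-one; 8 tert-butyl[4-(dimethoxymethyl)phenoxy]dimethylsilane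
Product: 9 rac-8-[(tert-butyldimethylsilyl)oxy]-2-{4-[(tert-butyldimethylsilyl)oxy]phenyl}-7,9-bis(3-methylbut-2-en-1-yl)-2H-1,3-benzodioxepin-5(4H)-one
Conditions: PPTS (10 mol%), benzene, 5 Å MS, 45 °C
Reagents that add atoms: none
Why: Acid-catalysed transacetalization; the primary hydroxyl exchanges first and the phenol then traps the oxocarbenium ion intramolecularly to close the seven-membered ring, driven by uptake of methanol. The weak acid should not enolize the aryl ketone, so contraction should not start here, and the racemic acetal stereocentre is erased in step 7.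

Step 7
Reactants: 9 rac-8-[(tert-butyldimethylsilyl)oxy]-2-{4-[(tert-butyldimethylsilyl)oxy]phenyl}-7,9-bis(3-methylbut-2-en-1-yl)-2H-1,3-benzodioxepin-5(4H)-one
Product: 11 (2R,3R)-7-[(tert-butyldimethylsilyl)oxy]-2-{4-[(tert-butyldimethylsilyl)oxy]phenyl}-3-hydroxy-6,8-bis(3-methylbut-2-en-1-yl)-2,3-dihydro-4H-chromen-4-one, via ring-opened oxocarbenium enediolate 10 (not isolated)
Conditions: Ni(OTf)2 (10 mol%), t-Bu-box [2,2'-(propane-2,2-diyl)bis(4-tert-butyl-4,5-dihydrooxazole)] (12 mol%, the enantiomer that delivers the (2R,3R) product), i-Pr2NEt (20 mol%), 4 Å MS, CH2Cl2, −20 °C to rt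
Reagents that add atoms: none
Why: Proposed new method: the bis(oxazoline)nickel(II) dication binds the α-alkoxy ketone of 9 as a five-membered chelate (ketone oxygen and the acetal oxygen on the CH2), the amine enolizes it, and heterolysis of the activated acetal C–O bond gives an O1-stabilized, p-silyloxyphenyl-conjugated oxocarbenium ion tethered to a chelated cis-enediolate (10), whose carbinol carbon (later C3) adds to the oxocarbenium carbon (C2) in a net O-to-C 1,2-shift that contracts the seven-membered ring to the chromanone; protonation of the nickel alkoxide by the ammonium ion releases 11 and the catalyst. The closest known reaction types are the Lewis-acid-promoted O-to-C rearrangement of cyclic enol acetals to oxacyclic carbonyl compounds (Petasis–Ferrier type, including the ring contraction of 4,5-dihydro-1,3-dioxepins), chiral Lewis acid-catalysed O-to-C rearrangements of chelating substrates through contact ion pairs, additions of nickel(II)–bis(oxazoline) enolates to acetal-derived oxocarbenium ions, and direct aldol additions of metal enediolates of 2-hydroxyacetophenones. The six-membered ring closes in a 6-(enolendo)-endo-trig mode, the topology of a Prins cyclization onto an endocyclic oxocarbenium ion. C3 is set by the ligand, since on the square-planar chelate model the required enantiomer shields the Si face of the enediolate carbon and the tethered electrophile adds to the Re face (3R); C2 is set by the substrate, since the E-oxocarbenium ion and the cis-enediolate place the aryl group and the C3 oxygen pseudo-equatorial in the sofa transition state, which gives the 2,3-trans (2R) product that is also the thermodynamically favoured isomer. The step needs cleavage of the acetal bond on the ketol side and not the C2–O1 bond, which the chelate secures by activating only that oxygen while the other ionization is unproductive and reversible, and it needs C–C bond formation in preference to Prins capture by the neighbouring prenyl group or hydrolysis, which the far higher nucleophilicity of the enediolate, the dry medium and the silyl cap on the flanking phenol should secure.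

Step 8
Reactants: 11 (2R,3R)-7-[(tert-butyldimethylsilyl)oxy]-2-{4-[(tert-butyldimethylsilyl)oxy]phenyl}-3-hydroxy-6,8-bis(3-methylbut-2-en-1-yl)-2,3-dihydro-4H-chromen-4-one
Product: 12 (2R,3R)-3,7-dihydroxy-2-(4-hydroxyphenyl)-6,8-bis(3-methylbut-2-en-1-yl)-2,3-dihydro-4H-chromen-4-one (lespeflorin B2)
Conditions: TBAF (2.2 equiv), AcOH (2.5 equiv), THF, 0 °C
Reagents that add atoms: none
Why: Fluoride cleavage of the two aryl silyl ethers; the acetic acid buffer keeps the phenols protonated, so neither C3 (enolization) nor C2 (quinone-methide ring opening) should epimerize, and the prenyl groups see no strong acid.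

**Compound list**

1 | 1-(2,4-dihydroxyphenyl)ethan-1-one | CC(=O)c1ccc(O)cc1O | starting material
2 | 1-(2,4-dihydroxy-3,5-diiodophenyl)ethan-1-one | CC(=O)c1cc(I)c(O)c(I)c1O | intermediate
3 | 1-{4-[(tert-butyldimethylsilyl)oxy]-2-hydroxy-3,5-diiodophenyl}ethan-1-one | CC(=O)c1cc(I)c(O[Si](C)(C)C(C)(C)C)c(I)c1O | intermediate
4 | 1-{4-[(tert-butyldimethylsilyl)oxy]-2-hydroxy-3,5-bis(3-methylbut-2-en-1-yl)phenyl}ethan-1-one | CC(=O)c1cc(CC=C(C)C)c(O[Si](C)(C)C(C)(C)C)c(CC=C(C)C)c1O | intermediate
5 | disodium phenoxide enolate of 4 | C=C([O-])c1cc(CC=C(C)C)c(O[Si](C)(C)C(C)(C)C)c(CC=C(C)C)c1[O-].[Na+].[Na+] | intermediate (not isolated)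
6 | 1-{4-[(tert-butyldimethylsilyl)oxy]-2-hydroxy-3,5-bis(3-methylbut-2-en-1-yl)phenyl}-2-hydroxyethan-1-one | OCC(=O)c1cc(CC=C(C)C)c(O[Si](C)(C)C(C)(C)C)c(CC=C(C)C)c1O | intermediate
7 | 4-[(tert-butyldimethylsilyl)oxy]benzaldehyde | O=Cc1ccc(O[Si](C)(C)C(C)(C)C)cc1 | starting material
8 | tert-butyl[4-(dimethoxymethyl)phenoxy]dimethylsilane | COC(OC)c1ccc(O[Si](C)(C)C(C)(C)C)cc1 | intermediate
9 | rac-8-[(tert-butyldimethylsilyl)oxy]-2-{4-[(tert-butyldimethylsilyl)oxy]phenyl}-7,9-bis(3-methylbut-2-en-1-yl)-2H-1,3-benzodioxepin-5(4H)-one | O=C1COC(c3ccc(O[Si](C)(C)C(C)(C)C)cc3)Oc2c(CC=C(C)C)c(O[Si](C)(C)C(C)(C)C)c(CC=C(C)C)cc12 | intermediate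
10 | ring-opened intermediate, nickel-bound, drawn without the metal: cis-enediolate of the ketol tethered to the aryloxy(aryl)carbenium (oxocarbenium) ion | [O-]/C=C(\O)c1cc(CC=C(C)C)c(O[Si](C)(C)C(C)(C)C)c(CC=C(C)C)c1[O+]=Cc1ccc(O[Si](C)(C)C(C)(C)C)cc1 | intermediate (not isolated)
11 | (2R,3R)-7-[(tert-butyldimethylsilyl)oxy]-2-{4-[(tert-butyldimethylsilyl)oxy]phenyl}-3-hydroxy-6,8-bis(3-methylbut-2-en-1-yl)-2,3-dihydro-4H-chromen-4-one | CC(C)=CCc1cc2c(c(CC=C(C)C)c1O[Si](C)(C)C(C)(C)C)O[C@H](c1ccc(O[Si](C)(C)C(C)(C)C)cc1)[C@@H](O)C2=O | intermediate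
12 | (2R,3R)-3,7-dihydroxy-2-(4-hydroxyphenyl)-6,8-bis(3-methylbut-2-en-1-yl)-2,3-dihydro-4H-chromen-4-one (lespeflorin B2) | CC(C)=CCc1cc2c(c(CC=C(C)C)c1O)O[C@H](c1ccc(O)cc1)[C@@H](O)C2=O | target

**Count**

Total steps: 8. Longest linear sequence: 7 steps (1 → 2 → 3 → 4 → 6 → 9 → 11 → 12); step 5 is a one-step side branch.

**Steps most likely to fail**

Step 7 (Proposed new method). The ion-pair collapse may proceed with poor facial selectivity, and the oxocarbenium ion may be diverted by Prins capture at the neighbouring prenyl group or by hydrolysis before the enediolate forms. Epimerization of the product on the Lewis acid is also possible. The fallback uses known chemistry, sets out from 4 and comes back at 12. Compound 4 is desilylated (TBAF, AcOH, THF) to 1-[2,4-dihydroxy-3,5-bis(3-methylbut-2-en-1-yl)phenyl]ethan-1-one F1. Both phenols are capped (MOMCl, NaH, DMF) to give 1-[2,4-bis(methoxymethoxy)-3,5-bis(3-methylbut-2-en-1-yl)phenyl]ethan-1-one F2. Claisen–Schmidt condensation with commercial 4-(methoxymethoxy)benzaldehyde (KOH, EtOH) gives the (E)-chalcone F3. Juliá–Colonna epoxidation (poly-L-leucine, urea–H2O2, DBU, THF) should give the (2R,3S)-epoxy ketone F4, since the nucleophilic peroxide leaves the prenyl groups alone. HCl in MeOH then removes the three MOM groups, and the freed 2'-phenol opens the epoxide 6-endo at the benzylic carbon with inversion, which gives 12 directly.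

Step 6. The hydrogen-bonded, hindered phenol may fail to close the seven-membered mixed acetal, or acid-mediated ring contraction may set in early without stereocontrol. The fallback forms the aryl–O–C2 bond under basic, irreversible conditions before the hydroxyl is introduced; it sets out from 4 (with 8 as the source of the electrophile) and comes back at 9. Compound 8 is converted with acetyl chloride into the α-chloro ether tert-butyl{4-[chloro(methoxy)methyl]phenoxy}dimethylsilane F5, used crude. The sodium phenoxide of 4 (NaH, THF, 0 °C) is alkylated with it to the mixed O-aryl O-methyl acetal F6. Enolate hydroxylation as in step 4, now on a mono-enolate, gives the hydroxy ketone F7. PPTS with 5 Å sieves closes the ring by intramolecular transacetalization through the primary hydroxyl, with loss of methanol, to give 9.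

Step 3. Allylic transposition during transmetalation and reductive elimination may give reverse-prenyl isomers, and the second coupling at the hindered C3 position may stall. The fallback sets out from 3 and comes back at 4. Stille coupling with allyltributylstannane (Pd(PPh3)4, DMF, 90 °C) gives the 3,5-diallyl ketone F8, which has no regiochemical ambiguity. Olefin cross-metathesis with excess 2-methylbut-2-ene (second-generation ruthenium benzylidene catalyst, CH2Cl2, 40 °C) then converts both allyl groups into prenyl groups and gives 4.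

**Further compounds**

F1 | step 7 | 1-[2,4-dihydroxy-3,5-bis(3-methylbut-2-en-1-yl)phenyl]ethan-1-one | CC(=O)c1cc(CC=C(C)C)c(O)c(CC=C(C)C)c1O
F2 | step 7 | 1-[2,4-bis(methoxymethoxy)-3,5-bis(3-methylbut-2-en-1-yl)phenyl]ethan-1-one | CC(=O)c1cc(CC=C(C)C)c(OCOC)c(CC=C(C)C)c1OCOC
F3 | step 7 | (E)-1-[2,4-bis(methoxymethoxy)-3,5-bis(3-methylbut-2-en-1-yl)phenyl]-3-[4-(methoxymethoxy)phenyl]prop-2-en-1-one | COCOc1ccc(/C=C/C(=O)c2cc(CC=C(C)C)c(OCOC)c(CC=C(C)C)c2OCOC)cc1
F4 | step 7 | [2,4-bis(methoxymethoxy)-3,5-bis(3-methylbut-2-en-1-yl)phenyl]{(2R,3S)-3-[4-(methoxymethoxy)phenyl]oxiran-2-yl}methanone | O=C(c1cc(CC=C(C)C)c(OCOC)c(CC=C(C)C)c1OCOC)[C@@H]1O[C@H]1c1ccc(OCOC)cc1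
F5 | step 6 | tert-butyl{4-[chloro(methoxy)methyl]phenoxy}dimethylsilane | COC(Cl)c1ccc(O[Si](C)(C)C(C)(C)C)cc1
F6 | step 6 | 1-{4-[(tert-butyldimethylsilyl)oxy]-2-[{4-[(tert-butyldimethylsilyl)oxy]phenyl}(methoxy)methoxy]-3,5-bis(3-methylbut-2-en-1-yl)phenyl}ethan-1-one | CC(=O)c1cc(CC=C(C)C)c(O[Si](C)(C)C(C)(C)C)c(CC=C(C)C)c1OC(OC)c1ccc(O[Si](C)(C)C(C)(C)C)cc1
F7 | step 6 | 1-{4-[(tert-butyldimethylsilyl)oxy]-2-[{4-[(tert-butyldimethylsilyl)oxy]phenyl}(methoxy)methoxy]-3,5-bis(3-methylbut-2-en-1-yl)phenyl}-2-hydroxyethan-1-one | OCC(=O)c1cc(CC=C(C)C)c(O[Si](C)(C)C(C)(C)C)c(CC=C(C)C)c1OC(OC)c1ccc(O[Si](C)(C)C(C)(C)C)cc1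
F8 | step 3 | 1-{3,5-diallyl-4-[(tert-butyldimethylsilyl)oxy]-2-hydroxyphenyl}ethan-1-one | CC(=O)c1cc(CC=C)c(O[Si](C)(C)C(C)(C)C)c(CC=C)c1O
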